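| flask | electrophile | nucleophile | remark | time |
|---|---|---|---|---|
| maple | 0.10 M | 0.15 M | run made earlier |  |
| larch | 0.10 M | 0.30 M | run made earlier |  |
| red | 0.10 M | 0.150 M (fed, over 20 min) | all else is in the flask from the start; the feed brings no volume worth counting | 50 min |
| amber | 0.10 M | 0.150 M | everything together at the start | 50 min |
| blue | 0.10 M | 0.150 M (in portions, 3, over 20 min) | first portion at the start, last at 20 min | 50 min |
| violet | 0.10 M (fed, over 20 min) | 0.150 M | all else is in the flask from the start; the feed brings no volume worth counting | 50 min |

| run | time / min | over-reaction product / % | target / % |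
|---|---|---|---|
| maple | 2.50 | 1.3 | 10.0 |
| maple | 8.00 | 6.9 | 7.2 |
| maple | 15.0 | 16.1 | 6.6 |
| maple | 20.0 | 18.2 | 5.7 |
| maple | 30.0 | 21.7 | 3.8 |
| maple | 40.0 | 22.4 | 0 |
| maple | 50.0 | 22.6 | 0.1 |
| larch | 0.250 | 0.4 | 4.0 |
| larch | 0.833 | 0.8 | 8.7 |
| larch | 1.33 | 2.6 | 14.3 |
| larch | 2.00 | 2.1 | 14.2 |
| larch | 3.00 | 3.2 | 16.2 |
| larch | 4.00 | 7.1 | 13.6 |
| larch | 5.00 | 6.9 | 14.1 |

(each reading ± 1 percentage point)

1. which flask leads in amount of over-reaction product, in percent of the electrophile charged ("all alike" within 1.5 percentage points) (red / amber / blue / violet / all alike)
2. how much over-reaction product is there at the end, in percent of the electrophile charged: red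
3. how much over-reaction product is there at the end, in percent of the electrophile charged: amber
4. how much over-reaction product is there at the end, in percent of the electrophile charged: blue
5. how much over-reaction product is there at the end, in percent of the electrophile charged: violet

- the numbers in the tables scatter by 1 percentage point (one standard deviation)
- what may be going on: electrophile + nucleophile -> acid set free + target; nucleophile + acid set free <-> protonated nucleophile; target -> over-reaction product; 2 nucleophile -> homo dimer

I had 4 end amounts and one ranking to find, and one question served them: where does the nucleophile go? In maple, target and over-reaction product sum to 0.0227 M at 50.0 min, with 77.3 % of the electrophile uncoupled, so the nucleophile is the limiting reagent. I took each coupling to cost two nucleophiles, the second caught by the acid set free, and the rest to go to homo dimer.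

I defined the crossover concentration Nc, the free nucleophile level at which dimerisation and coupling consume it equally. With the electrophile held near its charge, a batch charge N₀ then couples (Nc/2)·ln(1 + N₀/Nc). Putting maple's numbers in gave Nc = 0.0224 M. Larch's first reading gave a coupling constant k = 0.587 L mol⁻¹ min⁻¹, so I put the dimerisation loss constant at a = 5.24 L mol⁻¹ min⁻¹, both as readings with their scatter.

Amber repeats maple, so I expected about 22.6 %. In red, the feed f = 0.00750 M min⁻¹ balances both losses at N = 0.0283 M. Coupling at that level for the whole feed, plus the batch law for the tail, gave 42.3 %. The weak link was the start, since red's nucleophile climbs from zero. That climb costs ln(2)/√(af) = 3.50 min of feed time, which brought my figure for red to 36.5 %, target still included.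

Counting blue's portions as separate batches gave 39.4 %, target still included, which stood 2.9 percentage points above my figure for red, but both rest on constants read from scattered readings, so I did not rank the two. In violet, Nc grows with the electrophile fed, while dimerisation leaves a nucleophile level of 1/(at). These meet at 13.1 min, which gave 12.4 %.

The forecast named red at 36 %, with amber 22.7 %, blue 34.5 % and violet 9 %, lower than my blue and violet, and said “Feeding electrophile (violet) is worst”.

The flasks gave red 36.2 %, amber 23.1 %, blue 33.5 % and violet 7.92 %, so red leads.

    electrophile + nucleophile → acid set free + target (k = 0.0140 L mol⁻¹ s⁻¹)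
    nucleophile + acid set free ⇌ protonated nucleophile, settled at all times (K = 3700 L mol⁻¹)
    target → over-reaction product (k = 0.00210 s⁻¹)
    2 nucleophile → homo dimer (k = 0.0640 L mol⁻¹ s⁻¹)

At 20.0 min, red held 0.0242 M of free nucleophile beside 71.0 % of its electrophile, more than the 0.0159 M that Nc comes to when scaled to that electrophile. Violet came in under my 12.4 %. That reckoning contains no nucleophile charge, so it gives the same 12.4 % for the neighbouring violet flask with 0.38 M of nucleophile. That flask ended at 8.57 %, against 7.92 % in violet.

The data were computed on assumed constants; the scatter is artificial.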